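The pitfall is to treat this flask as a race against the clock, when its yield can be reckoned without one.

starting material 0.050 M; gas phase 4.1 mM (held); protic impurity 5.00 mM; time 3.0 h

1. the target standing at 3.0 h, as a percentage of the starting material charged
2. the change that raises the amount of target at 3.0 h, in percent of the starting material charged most ("none" if none brings more than 2 percentage points) (maple / alder / none)
3. amount of target at 3.0 h, in percent of the starting material charged, after alder

- maple: doubling the transfer coefficient of step 1, all else as stated
- alder: doubling the saturation concentration of gas phase, all else as stated

    gas phase ⇌ dissolved gas, rate k1*(csat - [dissolved gas]) (k1 = 0.0015 s⁻¹, csat = 4.1 mM)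
    starting material + dissolved gas → target (k2 = 0.15 M⁻¹ s⁻¹)
    starting material → side product (k3 = 2.0 × 10⁻⁴ s⁻¹)
    target ⇌ isomer of the product (K4 = 0.42, k4 = 9.9 × 10⁻⁴ s⁻¹)
    starting material + protic impurity → quenched substrate (k5 = 0.023 M⁻¹ s⁻¹)

Freeze the dissolved gas first. Transfer brings it toward balance with a half-life of 7.70 min, shorter still while starting material consumes it, and that is far shorter than the run, so I set delivery equal to use (the steady-state approximation). Target and isomer relax in 0.0575 h, also far faster than the run, so I give target a constant share of the pair, 70.4%.

Carry the break-even concentration, 30.7 mM: the starting material at which the side step consumes it as fast as an empty solution takes up gas. Beside it stands 10.0 mM, where dissolved gas sits at half saturation. The flask starts above break-even, so the side step leads at first.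

Integrating the gas route's share gives the pair as break-even times ln(1 + usable charge/(break-even + that second concentration)). I take the impurity off the charge, leaving 45.0 mM, and run to the end of the starting material. That gives target at 32.2%. Alder gives 42.3%, and maple 38.1%.

Turn the question round. Both changes double break-even, but maple doubles the second concentration too. A tie between them needs that concentration to be tiny beside break-even, and here it is a third of it.

The forecast said 32% (29% to 35%), chose alder, and put it at 39.5% (35% to 43%), since “Doubling the saturation concentration doubles the driving force at all times”. My alder figure is higher.

The simulation gives 30.6%, and alder at 40.6%, a gain of 10 percentage points against 6.3 points for maple.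

A neighbour flask holds 0.013 M of starting material, below break-even. There 15.1% of the charge ended quenched, so the reckoning runs on 11.0 mM and gives target at 39.9%. The simulated neighbour stands lower, at 36.2%, with side product at 33.4%.

The rate constants are those of an exercise.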